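Ring A (C1 = CMe2, C2 = CHOH, C3, C4=C5, C6 = chain-bearing CH) is closed last, at the C1–C6 bond, by a Lewis-acid-triggered, epoxide-initiated cation–olefin cyclization terminated by an allylsilane. The step exploits the C1(Me2)–C2(OH) pair as the trace of a 2,2-dimethyloxirane and the C4=C5 olefin as the trace of a C4 silane. The precursor is the acyclic C1–C11 chain already joined to silyl-protected epoxycyclohexene ring B: (2R)-C1,C2-oxirane, C4 SiMe3, (E)-C5=C6 olefin, C7≡C8 alkyne masking the (7E)-olefin. In one operation C1 becomes quaternary, C6 is set cis to the C2 hydroxyl through a chair relayed from the catalytically made oxirane, and silicon loss fixes C4=C5, both C4 epimers converging.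

Key step: step 19

Remark: ring A carbons are C1–C6, chain carbons C7–C11 and ring B carbons C1′–C6′ (C1′ quaternary oxirane carbon, C2′ oxirane CH, C3′ and C6′ carbinols, C4′ bearing CH2OH). TBS = tert-butyldimethylsilyl. The sense of induction of the chiral catalysts in steps 3 and 9 is assumed to follow the parent catalyst systems; the antipodal ligand is used if it does not.

Step 1
Reactants: 1 4-bromo-2,5-dimethoxybenzaldehyde
Product: 2 methyl 4-bromo-2,5-dimethoxybenzoate
Conditions: I2 (1.3 equiv), KOH (2.6 equiv), MeOH, 0 °C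
Reagents that add atoms: methanol CO
Why: Oxidative esterification of the aldehyde through its methyl hemiacetal installs the ester that later activates and directs the quinone Diels–Alder reaction, while aryl bromide and methyl ethers are untouched.

Step 2
Reactants: 2 methyl 4-bromo-2,5-dimethoxybenzoate
Product: 3 methyl 4-bromo-3,6-dioxocyclohexa-1,4-diene-1-carboxylate
Conditions: AgO (4 equiv), 6 M HNO3, dioxane, 25 °C
Reagents that add atoms: water O
Why: Oxidative demethylation of the 1,4-dimethoxyarene to the p-quinone (quinone oxygens from water, both methoxy groups leaving as methanol), with AgO chosen because ester and bromine deactivate the ring.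

Step 3
Reactants: 3 methyl 4-bromo-3,6-dioxocyclohexa-1,4-diene-1-carboxylate; 4 cyclopenta-1,3-diene
Product: 5 endo cycloadduct methyl 7-bromo-5,8-dioxo-1,4,5,8-tetrahydro-1,4-methanonaphthalene-4a(8aH)-carboxylate
Conditions: Sm(OTf)3 (10 mol %), (S,S)-Ph-pybox (11 mol %), 4 Å MS, CH2Cl2, −78 °C
Reagents that add atoms: none
Why: Catalytic asymmetric Diels–Alder reaction in which two-point binding of the ester and the adjacent quinone carbonyl to the chiral samarium complex activates only the ester-bearing C4′=C5′ bond, the endo transition state gives the cis ring fusion and the ligand selects the quinone face, so all four stereocentres of 5 arise together.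

Step 4
Reactants: 5 endo cycloadduct
Product: 6 7-bromo-4a-(hydroxymethyl)-1,4,4a,5,8,8a-hexahydro-1,4-methanonaphthalene-5,8-diol (both ring hydroxyls on the face of the norbornene bridge)
Conditions: i-Bu2AlH (7 equiv), CH2Cl2, −78 → 0 °C; aq. KNaC4H4O6 (potassium sodium tartrate)
Reagents that add atoms: none
Why: Hydride 1,2-reduction of both enone carbonyls and of the ester, with attack on the convex face of the folded endo adduct, so the new carbinols C3′ and C6′ carry oxygen on the bridge side and are cis to each other (substrate control by the bicyclic template).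

Step 5
Reactants: 6 triol
Product: 7 tris-TBS ether of 6
Conditions: TBSOTf (3.6 equiv), 2,6-lutidine, CH2Cl2, 0 → 25 °C
Reagents that add atoms: tert-butyldimethylsilyl triflate CC(C)(C)[Si](C)(C)OS(=O)(=O)C(F)(F)F
Why: Silylation with the silyl triflate copes with the hindered concave hydroxyls, and TBS ethers allow a single fluoride deprotection at the end.

Step 6
Reactants: 7 tris-TBS ether
Product: 8 (3S,6S)-1-bromo-3,6-bis(TBSO)-4-(TBSOCH2)cyclohexa-1,4-diene
Conditions: flash vacuum pyrolysis, 480 °C, 0.05 mbar, base-washed quartz tube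
Reagents that add atoms: none
Why: Retro-Diels–Alder reaction expels cyclopentadiene and unveils C4′=C5′; the cis-disiloxy-1,4-diene should survive because each ring hydrogen is trans to the remote silyloxy group, which excludes a concerted syn-1,4-elimination to the arene.

Step 7
Reactants: 9 but-2-yn-1-ol
Product: 11 (Z)-3-iodobut-2-en-1-ol, via cyclic alkenylaluminate 10 (not isolated)
Conditions: NaAlH2(OCH2CH2OMe)2 (1.5 equiv), Et2O, 0 °C; then I2, THF, −78 → 0 °C
Reagents that add atoms: iodine II
Why: Alkoxide-directed trans-hydroalumination places aluminium on the distal alkyne carbon in a five-membered aluminate, and iodinolysis with retention gives the (Z)-iodoalkene that fixes the C9=C10 geometry.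

Step 8
Reactants: 11 (Z)-3-iodobut-2-en-1-ol
Product: 12 (Z)-3-iodobut-2-enal
Conditions: MnO2 (15 equiv), CH2Cl2, 25 °C, dark; used at once
Reagents that add atoms: none
Why: MnO2 oxidation of the allylic alcohol under neutral conditions gives the enal without loss of the (Z) geometry.

Step 9
Reactants: 8 bromodiene; 12 (Z)-3-iodobut-2-enal
Product: 15 (1S,2Z)-1-[(3S,6S)-3,6-bis(TBSO)-4-(TBSOCH2)cyclohexa-1,4-dien-1-yl]-3-iodobut-2-en-1-ol, via alkenyllithium 13 (not isolated), via ethyl(alkenyl)zinc 14 (not isolated)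
Conditions: t-BuLi (2.0 equiv), Et2O, −78 °C; EtZnCl (from Et2Zn and ZnCl2), −78 → 0 °C; N,N,N′,N′-tetraethylethylenediamine; (+)-MIB (10 mol %), then 12, toluene, −20 → 0 °C; aq. NH4Cl
Reagents that add atoms: none
Why: Bromine–lithium exchange, transmetalation to zinc and amino-alcohol-catalysed enantioselective alkenylzinc addition (Re-face delivery to the aldehyde) should set C11 (S) under catalyst control, the alkenyl group transferring in preference to ethyl and the iodoalkene staying intact.

Step 10
Reactants: 15 dienyl carbinol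
Product: 16 epoxy alcohol (C1′,C2′-oxirane anti to both ring silyloxy groups and erythro to the C11 hydroxyl; ring B and C11 configured as in the target)
Conditions: VO(acac)2 (5 mol %), t-BuOOH (1.5 equiv), CH2Cl2, 0 °C
Reagents that add atoms: tert-butyl hydroperoxide CC(C)(C)OO
Why: Hydroxyl-directed vanadium-catalysed epoxidation reaches only C1′=C2′ (the iodoalkene is deactivated, C4′=C5′ is not allylic to the free hydroxyl), and the erythro transition state that avoids A(1,2) strain delivers oxygen to the face anti to both silyloxy groups, so C1′ and C2′ are set by C11 and by the ring in a matched sense.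

Step 11
Reactants: 16 epoxy alcohol
Product: 17 tetra-TBS (Z)-iodoalkene
Conditions: TBSOTf (1.5 equiv), 2,6-lutidine, CH2Cl2, −78 → −20 °C
Reagents that add atoms: tert-butyldimethylsilyl triflate CC(C)(C)[Si](C)(C)OS(=O)(=O)C(F)(F)F
Why: Silylation of the hindered C11 hydroxyl with the silyl triflate under buffered conditions leaves the oxirane intact and removes the last free hydroxyl before the Lewis-acid step.

Step 12
Reactants: 18 1,3-bis(trimethylsilyl)propyne; 19 1-bromo-3-methylbut-2-ene
Product: 21 trimethyl[6-methyl-1-(trimethylsilyl)hept-5-en-1-yn-3-yl]silane (racemic), via lithiated propyne 20 (not isolated)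
Conditions: n-BuLi (1.05 equiv), THF, −78 °C; then 19, −78 → 0 °C
Reagents that add atoms: none
Why: The silyl-stabilised propargyl anion is alkylated (SN2) at the propargylic carbon bearing the sp3 silicon; the new C4 centre is left racemic because step 19 erases it.

Step 13
Reactants: 21 bis-silane
Product: 22 trimethyl(6-methylhept-5-en-1-yn-3-yl)silane
Conditions: K2CO3 (0.2 equiv), MeOH, 0 °C
Reagents that add atoms: none
Why: Carbonate methanolysis cleaves only the C(sp)–Si bond (acetylide leaving group) and leaves the C(sp3)–Si bond in place.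

Step 14
Reactants: 22 terminal alkyne
Product: 24 (E)-(1-iodo-2,6-dimethylhepta-1,5-dien-3-yl)trimethylsilane, via alkenylalane 23 (not isolated)
Conditions: AlMe3 (3 equiv), Cp2ZrCl2 (0.3 equiv), CH2Cl2, 0 → 25 °C; then I2, THF, −30 °C; aq. Na2S2O3/NaHCO3
Reagents that add atoms: trimethylaluminium C[Al](C)C; iodine II
Why: Negishi zirconium-catalysed syn-carboalumination adds methyl and aluminium across the terminal alkyne and iodinolysis with retention gives the (E)-iodoalkene (iodine trans to C4), which fixes the C5=C6 geometry.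

Step 15
Reactants: 24 iodo diene
Product: 25 (E)-{1-[(2R)-3,3-dimethyloxiran-2-yl]-4-iodo-3-methylbut-3-en-2-yl}trimethylsilane (C4 epimers)
Conditions: D-fructose-derived Shi ketone (0.3 equiv), KHSO5 (as 2KHSO5·KHSO4·K2SO4), K2CO3, Bu4NHSO4, MeCN/CH2(OMe)2, aq. Na2B4O7 buffer (pH 10.5), 0 °C
Reagents that add atoms: potassium peroxymonosulfate [K+].OOS(=O)(=O)[O-]
Why: Shi epoxidation by the chiral dioxirane is chemoselective for the electron-rich isopropylidene olefin over the iodoalkene and should give the (2R)-oxirane through the spiro transition state (catalyst control).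

Step 16
Reactants: 25 iodo epoxide; 26 ethynyltrimethylsilane
Product: 27 (E)-{1-[(2R)-3,3-dimethyloxiran-2-yl]-3-methyl-6-(trimethylsilyl)hex-3-en-5-yn-2-yl}trimethylsilane
Conditions: PdCl2(PPh3)2 (3 mol %), CuI (6 mol %), i-Pr2NH, THF, 25 °C
Reagents that add atoms: none
Why: Sonogashira coupling of the unhindered (E)-alkenyl iodide proceeds with retention and introduces C7 and C8 without touching oxirane or allylsilane.

Step 17
Reactants: 27 silyl enyne
Product: 28 (E)-{1-[(2R)-3,3-dimethyloxiran-2-yl]-3-methylhex-3-en-5-yn-2-yl}trimethylsilane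
Conditions: K2CO3 (0.3 equiv), MeOH, 0 °C
Reagents that add atoms: none
Why: Selective methanolysis of the alkynyl C–Si bond frees the terminal alkyne while allyl C–Si bond and oxirane are inert to carbonate.

Step 18
Reactants: 17 tetra-TBS (Z)-iodoalkene; 28 terminal enyne
Product: 29 cyclization precursor (5E,9Z)-dienyne joining ring B through C11 to the C4-silyl C1,C2-epoxy chain (C4 epimers)
Conditions: Pd(PPh3)4 (5 mol %), CuI (10 mol %), i-Pr2NH, THF, 25 °C
Reagents that add atoms: none
Why: Sonogashira coupling forms the C8–C9 bond with retention of the (Z)-iodoalkene geometry, and both oxiranes, the allylsilane and the silyl ethers tolerate Pd(PPh3)4, CuI and the amine.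

Step 19
Reactants: 29 cyclization precursor
Product: 30 ring A alkynyl carbinol (2R; hydroxyl and C6 alkynyl group cis; C4=C5 olefin; ring B unchanged)
Conditions: MeAlCl2 (2.0 equiv), CH2Cl2, −90 → −78 °C; Et3N then aq. NaHCO3
Reagents that add atoms: none
Why: MeAlCl2 coordinates the unhindered 2,2-dimethyloxirane and ionizes its C1–O bond, the C5=C6 allylsilane attacks C1 through C6, and the C5 cation, β to silicon, collapses by loss of the silyl group to the C4=C5 olefin. The closest known reaction type is the Lewis-acid-promoted epoxide-initiated cation–olefin cyclization terminated by an allylsilane (epoxy-allylsilane cyclization). Ring A closes in a 6-endo-trig mode at the C5=C6 olefin and in the endo sense at the oxirane, attack taking place at the more substituted carbon C1 so that both oxirane carbons end up in the ring. C6 is set by the chair transition state with the C2–O bond equatorial and the (E)-olefin holding the alkynyl chain equatorial, so the C2 centre from the Shi epoxidation is relayed to the 2,6-cis ring, while C2 is retained because its C–O bond is not broken. The step needs chemoselective activation of one of two oxiranes, which the three flanking C–O bonds and the silyl ethers around the ring B oxirane should secure, and regioselective olefin formation, which the C4 silyl group secures for both C4 epimers because C4 becomes sp2.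

Step 20
Reactants: 30 ring A alkynyl carbinol
Product: 31 (7Z)-8-(benzyldimethylsilyl) diene
Conditions: [Cp*Ru(MeCN)3]PF6 (10 mol %), BnMe2SiH (1.5 equiv), CH2Cl2, 0 → 25 °C
Reagents that add atoms: benzyldimethylsilane C[SiH](C)Cc1ccccc1
Why: Cationic ruthenium-catalysed trans-hydrosilylation adds H and Si anti across the only alkyne (trisubstituted olefins are inert), which fixes C6 and C9 trans across C7=C8; the other regioisomer would converge in step 21.

Step 21
Reactants: 31 silyl diene
Product: 32 target CNP0389279.1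
Conditions: Bu4NF (8 equiv), THF, 0 → 25 °C
Reagents that add atoms: none
Why: Fluoride cleaves the four silyl ethers and the alkenyl C–Si bond (protodesilylation with retention) to give the (7E,9Z)-diene, and mild temperature should avoid Payne migration of the epoxy alcohols.

Compound list
1 | 4-bromo-2,5-dimethoxybenzaldehyde | COc1cc(C=O)c(OC)cc1Br | starting material
2 | methyl 4-bromo-2,5-dimethoxybenzoate | COC(=O)c1cc(OC)c(Br)cc1OC | intermediate
3 | methyl 4-bromo-3,6-dioxocyclohexa-1,4-diene-1-carboxylate | COC(=O)C1=CC(=O)C(Br)=CC1=O | intermediate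
4 | cyclopenta-1,3-diene | C1C=CC=C1 | starting material
5 | endo cycloadduct, methyl 7-bromo-5,8-dioxo-1,4,5,8-tetrahydro-1,4-methanonaphthalene-4a(8aH)-carboxylate (ring-fusion CO2Me and H cis and exo) | COC(=O)[C@]12C(=O)C=C(Br)C(=O)[C@H]1[C@H]1C=C[C@@H]2C1 | intermediate
6 | 7-bromo-4a-(hydroxymethyl)-1,4,4a,5,8,8a-hexahydro-1,4-methanonaphthalene-5,8-diol (ring hydroxyls cis, on the bridge face, trans to CH2OH) | OC[C@]12[C@@H](O)C=C(Br)[C@@H](O)[C@H]1[C@H]1C=C[C@@H]2C1 | intermediate
7 | tris-TBS ether of 6 | CC(C)(C)[Si](C)(C)OC[C@]12[C@@H](O[Si](C)(C)C(C)(C)C)C=C(Br)[C@@H](O[Si](C)(C)C(C)(C)C)[C@H]1[C@H]1C=C[C@@H]2C1 | intermediate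
8 | (3S,6S)-1-bromo-3,6-bis(TBSO)-4-(TBSOCH2)cyclohexa-1,4-diene (cis-disiloxy) | BrC1=C[C@H](O[Si](C)(C)C(C)(C)C)C(CO[Si](C)(C)C(C)(C)C)=C[C@@H]1O[Si](C)(C)C(C)(C)C | intermediate
9 | but-2-yn-1-ol | CC#CCO | starting material
10 | cyclic alkenylaluminate, sodium 2,2-bis(2-methoxyethoxy)-3-methyl-5H-1,2-oxaaluminol-2-uide | [Na+].CC1=CCO[Al-]1(OCCOC)OCCOC | intermediate
11 | (Z)-3-iodobut-2-en-1-ol | I/C(C)=C\CO | intermediate
12 | (Z)-3-iodobut-2-enal | I/C(C)=C\C=O | intermediate
13 | alkenyllithium from 8 (Li in place of Br) | [Li]C1=C[C@H](O[Si](C)(C)C(C)(C)C)C(CO[Si](C)(C)C(C)(C)C)=C[C@@H]1O[Si](C)(C)C(C)(C)C | intermediate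
14 | ethyl(alkenyl)zinc from 13 | CC[Zn]C1=C[C@H](O[Si](C)(C)C(C)(C)C)C(CO[Si](C)(C)C(C)(C)C)=C[C@@H]1O[Si](C)(C)C(C)(C)C | intermediate
15 | (1S,2Z)-1-[(3S,6S)-3,6-bis(TBSO)-4-(TBSOCH2)cyclohexa-1,4-dien-1-yl]-3-iodobut-2-en-1-ol | I/C(C)=C\[C@H](O)C1=C[C@H](O[Si](C)(C)C(C)(C)C)C(CO[Si](C)(C)C(C)(C)C)=C[C@@H]1O[Si](C)(C)C(C)(C)C | intermediate
16 | epoxy alcohol: C1′,C2′-oxirane anti to the C3′ and C6′ silyloxy groups, erythro to the free C11 hydroxyl, (Z)-2-iodopropenyl on C11 | I/C(C)=C\[C@H](O)[C@]12O[C@H]1[C@H](O[Si](C)(C)C(C)(C)C)C(CO[Si](C)(C)C(C)(C)C)=C[C@@H]2O[Si](C)(C)C(C)(C)C | intermediate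
17 | C11 TBS ether of 16 (tetra-TBS (Z)-iodoalkene) | I/C(C)=C\[C@H](O[Si](C)(C)C(C)(C)C)[C@]12O[C@H]1[C@H](O[Si](C)(C)C(C)(C)C)C(CO[Si](C)(C)C(C)(C)C)=C[C@@H]2O[Si](C)(C)C(C)(C)C | intermediate
18 | 1,3-bis(trimethylsilyl)propyne | C[Si](C)(C)CC#C[Si](C)(C)C | starting material
19 | 1-bromo-3-methylbut-2-ene | CC(C)=CCBr | starting material
20 | 1-lithio-1,3-bis(trimethylsilyl)prop-2-yne | [Li]C(C#C[Si](C)(C)C)[Si](C)(C)C | intermediate
21 | trimethyl[6-methyl-1-(trimethylsilyl)hept-5-en-1-yn-3-yl]silane (racemic) | C[Si](C)(C)C#CC(CC=C(C)C)[Si](C)(C)C | intermediate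
22 | trimethyl(6-methylhept-5-en-1-yn-3-yl)silane (racemic) | C#CC(CC=C(C)C)[Si](C)(C)C | intermediate
23 | (E)-dimethyl[2,6-dimethyl-3-(trimethylsilyl)hepta-1,5-dien-1-yl]alane | C[Al](C)/C=C(\C)C(CC=C(C)C)[Si](C)(C)C | intermediate
24 | (E)-(1-iodo-2,6-dimethylhepta-1,5-dien-3-yl)trimethylsilane (racemic) | I/C=C(\C)C(CC=C(C)C)[Si](C)(C)C | intermediate
25 | (E)-{1-[(2R)-3,3-dimethyloxiran-2-yl]-4-iodo-3-methylbut-3-en-2-yl}trimethylsilane (both C4 epimers) | I/C=C(\C)C(C[C@H]1OC1(C)C)[Si](C)(C)C | intermediate
26 | ethynyltrimethylsilane | C#C[Si](C)(C)C | starting material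
27 | (E)-{1-[(2R)-3,3-dimethyloxiran-2-yl]-3-methyl-6-(trimethylsilyl)hex-3-en-5-yn-2-yl}trimethylsilane (both C4 epimers) | C[Si](C)(C)C#C/C=C(\C)C(C[C@H]1OC1(C)C)[Si](C)(C)C | intermediate
28 | (E)-{1-[(2R)-3,3-dimethyloxiran-2-yl]-3-methylhex-3-en-5-yn-2-yl}trimethylsilane (both C4 epimers) | C#C/C=C(\C)C(C[C@H]1OC1(C)C)[Si](C)(C)C | intermediate
29 | cyclization precursor: tetra-TBS ring B epoxide (as in 17) carrying on C11 the (9Z)-C10=C9(Me)–C8≡C7–(5E)-C6H=C5(Me)–C4H(SiMe3)–C3H2–(2R)-oxirane chain (both C4 epimers) | CC1(C)O[C@@H]1CC([Si](C)(C)C)/C(C)=C/C#C/C(C)=C\[C@H](O[Si](C)(C)C(C)(C)C)[C@]12O[C@H]1[C@H](O[Si](C)(C)C(C)(C)C)C(CO[Si](C)(C)C(C)(C)C)=C[C@@H]2O[Si](C)(C)C(C)(C)C | intermediate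
30 | ring A alkynyl carbinol: (2R)-hydroxyl cis to the C6 alkynyl group, C4=C5 olefin, C7≡C8 alkyne, (9Z)-olefin, tetra-TBS ring B | CC1=CC[C@@H](O)C(C)(C)[C@H]1C#C/C(C)=C\[C@H](O[Si](C)(C)C(C)(C)C)[C@]12O[C@H]1[C@H](O[Si](C)(C)C(C)(C)C)C(CO[Si](C)(C)C(C)(C)C)=C[C@@H]2O[Si](C)(C)C(C)(C)C | intermediate
31 | (7Z,9Z)-8-(benzyldimethylsilyl) diene (C6 and C9 trans across C7=C8), tetra-TBS ring B | CC1=CC[C@@H](O)C(C)(C)[C@H]1/C=C(/C(C)=C\[C@H](O[Si](C)(C)C(C)(C)C)[C@]12O[C@H]1[C@H](O[Si](C)(C)C(C)(C)C)C(CO[Si](C)(C)C(C)(C)C)=C[C@@H]2O[Si](C)(C)C(C)(C)C)[Si](C)(C)Cc1ccccc1 | intermediate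
32 | CNP0389279.1, (2R,6S,7E,9Z,11S,1′R,2′S,3′R,6′S) in the numbering of the remark | CC1=CC[C@@H](O)C(C)(C)[C@H]1/C=C/C(C)=C\[C@H](O)[C@]12O[C@H]1[C@H](O)C(CO)=C[C@@H]2O | target

Total step count: 21. Longest linear sequence: 13 steps (steps 1–6, 9–11 and 18–21, from 1).

Steps most likely to fail

Step 19. The Lewis acid may fail to discriminate between the two oxiranes or may ionize the C11 silyl ether. The alkyne-bearing C6 may be too weak a nucleophile, so that a hydride shift to the C2 ketone or 5-exo attack at C5 competes. The C4 epimer that cannot hold silicon anti in the chair may leak through a boat to the C6 epimer. As a fallback, the ring closure is moved ahead of the fragment union. Setting out from 27, MeAlCl2 in CH2Cl2 at −78 °C should give, by the same epoxy-allylsilane cyclization on a substrate without a second oxirane or silyl ethers, the ring A silylalkyne F1, from which any C6 epimer can be separated. Methanolysis with K2CO3 in MeOH then gives the ring A terminal alkyne F2, and Sonogashira coupling of F2 with 17 (Pd(PPh3)4, CuI, i-Pr2NH) comes back to the route at 30.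

Step 9. The hindered, chiral alkenylzinc may transfer slowly, ethyl transfer may compete, and the facial preference of the substrate may oppose that of the ligand. As a fallback, C11 is set by ketone reduction instead. Setting out from 8, bromine–lithium exchange (t-BuLi, Et2O, −78 °C) and direct addition to 12 give the carbinol as a C11 epimer mixture F3. Dess–Martin oxidation gives the cross-conjugated dienone F4. Corey–Bakshi–Shibata reduction with the (R)-methyl oxazaborolidine and catecholborane (ring dienyl as the large group) comes back at 15. Any residual (11R) epimer would be mismatched in step 10 and left behind there.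

Step 6. Material may be lost by aromatization through silanol loss at the pyrolysis temperature, or the non-conjugated adduct may revert incompletely. As a fallback, the ester is kept through the cycloreversion so that the emerging olefin is conjugated and the reaction can run in solution. Setting out from 5, Luche reduction (NaBH4, CeCl3·7H2O, MeOH, −78 °C) gives the diol ester F5 and silylation (TBSOTf, 2,6-lutidine) the bis-TBS ester F6. Heating in Ph2O at 230 °C should give the diene ester F7. Reduction with i-Bu2AlH at −78 °C gives the allylic alcohol F8, and silylation (TBSCl, imidazole) comes back at 8.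

Further compounds
F1 | step 19 | (1R)-2,2,4-trimethyl-3-[(trimethylsilyl)ethynyl]cyclohex-4-en-1-ol, hydroxyl and alkynyl group cis | CC1=CC[C@@H](O)C(C)(C)[C@H]1C#C[Si](C)(C)C
F2 | step 19 | (1R)-3-ethynyl-2,2,4-trimethylcyclohex-4-en-1-ol, hydroxyl and ethynyl group cis | CC1=CC[C@@H](O)C(C)(C)[C@H]1C#C
F3 | step 9 | C11 epimer mixture of 15 | I/C(C)=C\C(O)C1=C[C@H](O[Si](C)(C)C(C)(C)C)C(CO[Si](C)(C)C(C)(C)C)=C[C@@H]1O[Si](C)(C)C(C)(C)C
F4 | step 9 | (Z)-1-[(3S,6S)-3,6-bis(TBSO)-4-(TBSOCH2)cyclohexa-1,4-dien-1-yl]-3-iodobut-2-en-1-one | I/C(C)=C\C(=O)C1=C[C@H](O[Si](C)(C)C(C)(C)C)C(CO[Si](C)(C)C(C)(C)C)=C[C@@H]1O[Si](C)(C)C(C)(C)C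
F5 | step 6 | methyl 7-bromo-5,8-dihydroxy-1,4,5,8-tetrahydro-1,4-methanonaphthalene-4a(8aH)-carboxylate, hydroxyls cis on the bridge face | COC(=O)[C@]12[C@@H](O)C=C(Br)[C@@H](O)[C@H]1[C@H]1C=C[C@@H]2C1
F6 | step 6 | bis-TBS ether of F5 | COC(=O)[C@]12[C@@H](O[Si](C)(C)C(C)(C)C)C=C(Br)[C@@H](O[Si](C)(C)C(C)(C)C)[C@H]1[C@H]1C=C[C@@H]2C1
F7 | step 6 | methyl (3S,6S)-4-bromo-3,6-bis(TBSO)cyclohexa-1,4-diene-1-carboxylate | BrC1=C[C@H](O[Si](C)(C)C(C)(C)C)C(C(=O)OC)=C[C@@H]1O[Si](C)(C)C(C)(C)C
F8 | step 6 | [(3S,6S)-4-bromo-3,6-bis(TBSO)cyclohexa-1,4-dien-1-yl]methanol | BrC1=C[C@H](O[Si](C)(C)C(C)(C)C)C(CO)=C[C@@H]1O[Si](C)(C)C(C)(C)C
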